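## The problem

The target 15 is a 2,5-diaryl-3,4-dimethyltetrahydrofuran. In the discussion the ring is numbered O1, C2 (ring A, 3,4-dimethoxyphenyl), C3 (methyl), C4 (methyl), C5 (ring B, 4-hydroxy-3,5-dimethoxyphenyl), which makes the target (2S,3S,4R,5R). The two aryl groups are cis to each other, the two methyls are cis to each other, and each aryl group is trans to the methyl beside it. With identical aryl groups the molecule would be meso, so the absolute configuration lies entirely in which end of a symmetric core receives which ring. The cis pair of methyls at C3/C4 is the demanding relationship, because it cannot be corrected by equilibration once made. C2 and C5 are easier: a reagent bonding to either carbon prefers the face away from the adjacent methyl, so C3/C4 can control C2/C5 but not the reverse. Both benzylic C–O bonds carry electron-rich rings and ionize under Brønsted or Lewis acid, and the 2,6-dimethoxyphenol of ring B is easily oxidized towards a quinone methide through C5–H, so it should stay masked until the end. The enabling feature is that O1, C2, C3, C4 and C5 map onto the oxygen bridge, the bridgeheads and the exo-substituted carbons of a 7-oxanorbornene, whose two alkene carbons sit where the two aryl ipso carbons sit in 15.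

## Retrosynthesis

**15 from 14 (O–Si bond).** The phenol of ring B is carried as a triisopropylsilyl ether and released last with buffered fluoride. This is the only deprotection; it needs no acid, oxidant or hydrogen, all of which threaten the benzylic ethers.

**14 from 11 and 13 (C5–ring B bond).** The C5–aryl bond is cut to a C5 carboxylic acid in 11 and aryl bromide 13, which comes in one step from bromophenol 12. The forward reaction is a nickel/photoredox decarboxylative arylation through a C5 α-oxy radical. This is preferred to a carbonyl-addition or oxocarbenium construction because it is neutral and leaves the C2 benzylic ether alone. The C5 configuration of 11 is irrelevant because it is erased at the radical stage. The reaction must deliver the aryl group trans to the C4 methyl.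

**11 from 10, and 10 from 8 and 9 (C2–ring A bond).** The same disconnection at C2 leads through methyl ester 10 to hemiester 8 and bromide 9. Ring A goes on first because it has no protecting group and tolerates the saponification of 10 to 11, which a phenol silyl ether would not. Hemiester 8 has no aryl group and only the C3/C4 stereocenters carry information. The reaction must deliver ring A trans to the C3 methyl.

**8 from 7, and 7 from 6 (ester C–O bond, desymmetrization).** Removing the ester methyl and closing the two carboxyls gives the bridged meso anhydride 7, formed by dehydration of meso diacid 6. The forward alcoholysis under a cinchona-derived catalyst is the only step where absolute configuration enters: it decides which carboxyl becomes ring A. A chiral-pool or auxiliary solution would cost more steps for the same information.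

**6 from 4 (key step; the two carboxyl carbons rejoined as C=C).** Joining the carboxyl carbons of 6 gives exo,exo-5,6-dimethyl-7-oxanorbornene 4. The forward oxidative cleavage forms no skeletal bond and no stereocenter. It releases a monocycle in which the carboxyls are cis by necessity and trans to the exo methyls. All relative configuration is thus fixed by a rigid bicycle, not negotiated in a ring-forming transition state.

**4 from 3, 2 and 1 (C–O bonds at the future methyls).** The methyls of 4 are the fully reduced carbonyl carbons of the commercial exo Diels–Alder adduct 1, reached through diol 2 and bis-mesylate 3. The exo geometry of 1 supplies the cis-dimethyl relationship. Only standard reductions are asked for.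

## Roads not taken

**Alternative 1:** Hydrogen-atom-transfer reductive cyclization.
- Cut: the C3–C4 bond and one C–H bond of each methyl, leading to the unsymmetrical bis(1-arylallyl) ether A1.
- Forward: Mn(dpm)3 with PhSiH3 and tert-butyl hydroperoxide transfers a hydrogen atom to a terminal alkene carbon; the secondary radical closes 5-exo onto the other vinyl group and the primary radical is reduced, giving the silyl ether A2 of the target.
- Merits: the ring, C3–C4 and both methyls form in one step, A2 is one deprotection from 15, and the route would be about half the length of the chosen one.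
- Weak points: A1 is an ether of two secondary alcohols that are both benzylic and allylic, with both carbinol centers defined; the etherifications that join such alcohols ionize them, with racemization and allylic transposition. C3 and C4 are then set together in one flexible chair-like transition state whose preference for cis methyls is weak, so diastereomers of very similar polarity are expected. Plain reduction of each alkene and isomerization of the allyl ether compete.
- Comparison: Alternative 1 is clearly better in step count and convergence. The chosen plan sets against this that the 3,4-cis relationship is inherited from a bicycle and cannot be formed wrongly, and that each aryl-bearing center is set singly beside a fixed methyl.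

**Alternative 2:** Desymmetrizing arylzinc coupling.
- Cut: the C2–ring A bond as an aryl ketone, back to meso-2,3-dimethylsuccinic anhydride A3.
- Forward: a chiral rhodium–phosphoramidite catalyst from [Rh(cod)Cl]2, or Pd(OAc)2 with a Josiphos ligand, inserts into one enantiotopic acyl–oxygen bond and couples with the arylzinc made from 9, giving keto acid A4. Ketone reduction, lactonization, lactol formation and introduction of ring B through an oxocarbenium ion would follow.
- Merits: this coupling is established on exactly this class of anhydride, it fixes C3/C4 in the absolute sense and attaches ring A in the first step, and the route could finish in six or seven steps. In step count and in the reliability of enantiocontrol it is better than the chosen plan.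
- Weak points: C3 of A4 is α to an aryl ketone and epimerizes easily to the trans-dimethyl series, the one error that cannot be repaired. C2 then depends on a diastereoselective ketone reduction. C5 must be made under Lewis acid while the ionizable ring A benzylic ether is already present.
- Comparison: the chosen plan is longer and rests on a less precedented desymmetrization. It sets against this that C3/C4 are never enolizable, that both C–aryl bonds form under neutral radical conditions, and that the two aryl halides are introduced late and can be varied.

**Alternative 3:** Auxiliary-directed furan hydrogenation.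
- Cut: the four ring C–H bonds, back to the furoyl prolinate A5.
- Forward: hydrogen over Rh/Al2O3 adds to one face of the furan under the influence of the appropriate proline ester enantiomer, giving the all-cis tetrahydrofuran A6.
- Merits: A5 is assembled by flat, reliable chemistry, four stereocenters appear in one step, and no desymmetrization is needed because the auxiliary sets C3/C4. Ring B is present from the start.
- Weak points: syn addition places both the C2 carbonyl and the C5 aryl group cis to the methyls, whereas 15 needs both trans. C2 could be inverted through the amide enolate, but C5 has no acidifying group and can be inverted only by acid ionization of the benzylic ether, which is unselective. Tetrasubstituted 2-arylfurans hydrogenate slowly, with competing hydrogenolysis of the C5–O bond and saturation of the electron-rich arene. The hindered amide must still be hydrolysed and the acid exchanged for ring A by the same decarboxylative arylation used here.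
- Comparison: Alternative 3 has the easier starting material, but it ends at the same end game with C5 wrong; the chosen plan reaches that stage with C3, C4 and C5 correct.

Key step: step 4

Assumption: the quinidine-derived catalyst is taken to open anhydride 7 so that the free acid remains on the carbon destined for ring A; if the sense of induction is the reverse, the quinine-derived pseudoenantiomer is used instead and nothing else changes.

## Route

Step 1
Reactants: 1 exo-7-oxabicyclo[2.2.1]hept-5-ene-2,3-dicarboxylic anhydride (exo Diels–Alder adduct of furan and maleic anhydride, meso)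
Product: 2 exo,exo-7-oxabicyclo[2.2.1]hept-5-ene-2,3-diyldimethanol (meso)
Conditions: LiAlH4, THF, 0 °C to rt; aqueous NaOH work-up
Reagents that add atoms: none
Why: Hydride reduction of a cyclic anhydride to the 1,4-diol; the four ring stereocenters are untouched, and the low temperature keeps the adduct from retro-Diels–Alder fragmentation.

Step 2
Reactants: 2 exo,exo-7-oxabicyclo[2.2.1]hept-5-ene-2,3-diyldimethanol
Product: 3 exo,exo-7-oxabicyclo[2.2.1]hept-5-ene-2,3-diylbis(methylene) dimethanesulfonate (meso)
Conditions: MsCl, Et3N, CH2Cl2, 0 °C
Reagents that add atoms: methanesulfonyl chloride, CS(=O)(=O)Cl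
Why: Sulfonylation of two primary alcohols; no stereocenter is involved.

Step 3
Reactants: 3 exo,exo-7-oxabicyclo[2.2.1]hept-5-ene-2,3-diylbis(methylene) dimethanesulfonate
Product: 4 (1R,4S,5R,6S)-5,6-dimethyl-7-oxabicyclo[2.2.1]hept-2-ene (exo,exo; meso)
Conditions: LiBEt3H, THF, 0 °C to rt
Reagents that add atoms: none
Why: SN2 displacement of the primary mesylates by hydride (trialkylborohydride reduction); the alkene and the bridging ether are inert, and the volatile product should be carried on as a concentrated solution.

Step 4
Reactants: 4 (1R,4S,5R,6S)-5,6-dimethyl-7-oxabicyclo[2.2.1]hept-2-ene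
Product: 6 meso-(2R,3R,4S,5S)-3,4-dimethyloxolane-2,5-dicarboxylic acid, via meso-3,4-dimethyloxolane-2,5-dicarbaldehyde 5 (not isolated)
Conditions: RuCl3·xH2O (3 mol%), NaIO4 (4.2 equiv), EtOAc/MeCN/H2O, 0 °C to rt
Reagents that add atoms: sodium periodate, [Na+].[O-]I(=O)(=O)=O; water, O
Why: Periodate oxidizes RuCl3 to ruthenium tetroxide, which adds across the strained C2=C3 bond of 4 in a concerted [3+2] manner; the cyclic ruthenate diester fragments with C–C cleavage to dialdehyde 5 and RuO2, which periodate returns to RuO4, and the aldehyde hydrates are oxidized on to the acids. The closest known reaction type is the RuCl3/NaIO4 cleavage of norbornene and of 7-oxanorbornenes to cis-1,3-dicarboxylic acids of cyclopentane and tetrahydrofuran. No ring is closed and no skeletal bond is formed; the bicycle is opened to the monocycle. No stereocenter is created: the bridgeheads C1 and C4 become C2 and C5 of the tetrahydrofuran with their configuration untouched, so the carboxyls are cis by construction and trans to the exo methyls. The step needs only chemoselectivity, alkene against α-oxy C–H: the bridgehead C–H bonds of 4 cannot develop oxocarbenium character, and in 5 and 6 the same bonds are deactivated by the adjacent carbonyl groups. Epimerization at the aldehyde stage is the one stereochemical hazard and is limited by fast in situ oxidation in the mildly acidic two-phase medium. Because 4 is meso and its alkene carbons are equivalent, there is no regiochemical question.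

Step 5
Reactants: 6 meso-(2R,3R,4S,5S)-3,4-dimethyloxolane-2,5-dicarboxylic acid
Product: 7 meso-(1R,5S,6S,7R)-6,7-dimethyl-3,8-dioxabicyclo[3.2.1]octane-2,4-dione
Conditions: Ac2O, 80 °C; evaporation with toluene
Reagents that add atoms: none
Why: Cyclodehydration of a cis-1,3-diacid; only the cis diacid can close to the bridged six-membered anhydride, and the isomer with carboxyls trans to the methyls is the less crowded one, so no epimerization is expected.

Step 6
Reactants: 7 meso-(1R,5S,6S,7R)-6,7-dimethyl-3,8-dioxabicyclo[3.2.1]octane-2,4-dione
Product: 8 (2S,3S,4R,5R)-5-(methoxycarbonyl)-3,4-dimethyloxolane-2-carboxylic acid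
Conditions: hydroquinidine anthraquinone-1,4-diyl diether, (DHQD)2AQN (20 mol%), MeOH (10 equiv), Et2O, −40 °C; 1 M HCl wash
Reagents that add atoms: methanol, CO
Why: Cinchona-alkaloid-catalysed enantioselective alcoholysis of a meso cyclic anhydride (general-base activation of methanol by the quinuclidine nitrogen); the catalyst selects one of the two enantiotopic carbonyls, which fixes C3 and C4 in the absolute sense by deciding which end keeps the free acid; no stereocenter is formed or inverted.

Step 7
Reactants: 8 (2S,3S,4R,5R)-5-(methoxycarbonyl)-3,4-dimethyloxolane-2-carboxylic acid; 9 4-bromo-1,2-dimethoxybenzene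
Product: 10 methyl (2R,3R,4S,5S)-5-(3,4-dimethoxyphenyl)-3,4-dimethyloxolane-2-carboxylate
Conditions: Ir[dF(CF3)ppy]2(dtbbpy)PF6 (2 mol%), NiCl2·glyme (10 mol%), dtbbpy (15 mol%), Cs2CO3, DMF, blue LEDs, rt
Reagents that add atoms: none
Why: Nickel/photoredox decarboxylative arylation of an α-oxy acid: the carboxylate is oxidized by the excited iridium photocatalyst, CO2 is lost, and the α-oxy radical is captured by the aryl nickel bromide formed from zerovalent nickel and 9; reductive elimination forms the C–ring A bond. The configuration of the acid carbon is erased at the radical stage and set anew by nickel bonding on the face away from the adjacent methyl, the 1,2-trans preference known from furanosyl radical arylations, which also places ring A cis to the remote ester.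

Step 8
Reactants: 10 methyl (2R,3R,4S,5S)-5-(3,4-dimethoxyphenyl)-3,4-dimethyloxolane-2-carboxylate
Product: 11 (2R,3R,4S,5S)-5-(3,4-dimethoxyphenyl)-3,4-dimethyloxolane-2-carboxylic acid
Conditions: LiOH·H2O, THF/H2O, 0 °C to rt; then 1 M HCl to pH 3
Reagents that add atoms: lithium hydroxide, [Li+].[OH-]
Why: Ester saponification; the benzylic ether is stable to base, and any epimerization at the carboxyl-bearing carbon is harmless because that center becomes a radical in step 10.

Step 9
Reactants: 12 4-bromo-2,6-dimethoxyphenol
Product: 13 (4-bromo-2,6-dimethoxyphenoxy)tri(propan-2-yl)silane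
Conditions: TIPSCl, imidazole, DMF, rt
Reagents that add atoms: triisopropylsilyl chloride, CC(C)[Si](Cl)(C(C)C)C(C)C
Why: Silylation of a phenol; the bulky triisopropylsilyl group is chosen so that the aryl silyl ether withstands carbonate in DMF during step 10.

Step 10
Reactants: 11 (2R,3R,4S,5S)-5-(3,4-dimethoxyphenyl)-3,4-dimethyloxolane-2-carboxylic acid; 13 (4-bromo-2,6-dimethoxyphenoxy)tri(propan-2-yl)silane
Product: 14 {4-[(2R,3R,4S,5S)-5-(3,4-dimethoxyphenyl)-3,4-dimethyloxolan-2-yl]-2,6-dimethoxyphenoxy}tri(propan-2-yl)silane
Conditions: Ir[dF(CF3)ppy]2(dtbbpy)PF6 (2 mol%), NiCl2·glyme (10 mol%), dtbbpy (15 mol%), Cs2CO3, DMF, blue LEDs, rt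
Reagents that add atoms: none
Why: Second nickel/photoredox decarboxylative arylation of an α-oxy acid; the radical at the ring B carbon is arylated on the face away from the neighbouring methyl, which is also the face of ring A, giving the 2,5-cis diaryl array with each aryl trans to its adjacent methyl.

Step 11
Reactants: 14 {4-[(2R,3R,4S,5S)-5-(3,4-dimethoxyphenyl)-3,4-dimethyloxolan-2-yl]-2,6-dimethoxyphenoxy}tri(propan-2-yl)silane
Product: 15 4-[(2R,3R,4S,5S)-5-(3,4-dimethoxyphenyl)-3,4-dimethyloxolan-2-yl]-2,6-dimethoxyphenol (target)
Conditions: Bu4NF, AcOH, THF, 0 °C
Reagents that add atoms: none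
Why: Fluoride cleavage of an aryl silyl ether; buffering with acetic acid keeps the oxidation-prone 2,6-dimethoxyphenolate from accumulating, and no stereocenter is touched.

## Compound list

1 | exo-7-oxabicyclo[2.2.1]hept-5-ene-2,3-dicarboxylic anhydride, (3aR,4S,7R,7aS)-3a,4,7,7a-tetrahydro-4,7-epoxy-2-benzofuran-1,3-dione (meso) | C1=C[C@H]2O[C@@H]1[C@@H]3C(=O)OC(=O)[C@H]23 | starting material
2 | exo,exo-7-oxabicyclo[2.2.1]hept-5-ene-2,3-diyldimethanol (meso) | C1=C[C@H]2O[C@@H]1[C@H](CO)[C@@H]2CO | intermediate
3 | exo,exo-7-oxabicyclo[2.2.1]hept-5-ene-2,3-diylbis(methylene) dimethanesulfonate (meso) | C1=C[C@H]2O[C@@H]1[C@H](COS(C)(=O)=O)[C@@H]2COS(C)(=O)=O | intermediate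
4 | (1R,4S,5R,6S)-5,6-dimethyl-7-oxabicyclo[2.2.1]hept-2-ene (exo,exo; meso) | C1=C[C@H]2O[C@@H]1[C@H](C)[C@@H]2C | intermediate
5 | meso-(2R,3R,4S,5S)-3,4-dimethyloxolane-2,5-dicarbaldehyde (not isolated) | O=C[C@H]1O[C@@H](C=O)[C@H](C)[C@@H]1C | intermediate
6 | meso-(2R,3R,4S,5S)-3,4-dimethyloxolane-2,5-dicarboxylic acid (carboxyls cis, methyls cis, carboxyls trans to methyls) | OC(=O)[C@H]1O[C@@H](C(=O)O)[C@H](C)[C@@H]1C | intermediate
7 | meso-(1R,5S,6S,7R)-6,7-dimethyl-3,8-dioxabicyclo[3.2.1]octane-2,4-dione | O=C1OC(=O)[C@H]2O[C@@H]1[C@H](C)[C@@H]2C | intermediate
8 | (2S,3S,4R,5R)-5-(methoxycarbonyl)-3,4-dimethyloxolane-2-carboxylic acid | OC(=O)[C@H]1O[C@@H](C(=O)OC)[C@H](C)[C@@H]1C | intermediate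
9 | 4-bromo-1,2-dimethoxybenzene | COc1ccc(Br)cc1OC | starting material
10 | methyl (2R,3R,4S,5S)-5-(3,4-dimethoxyphenyl)-3,4-dimethyloxolane-2-carboxylate | COc1ccc([C@H]2O[C@@H](C(=O)OC)[C@H](C)[C@@H]2C)cc1OC | intermediate
11 | (2R,3R,4S,5S)-5-(3,4-dimethoxyphenyl)-3,4-dimethyloxolane-2-carboxylic acid | COc1ccc([C@H]2O[C@@H](C(=O)O)[C@H](C)[C@@H]2C)cc1OC | intermediate
12 | 4-bromo-2,6-dimethoxyphenol | COc1cc(Br)cc(OC)c1O | starting material
13 | (4-bromo-2,6-dimethoxyphenoxy)tri(propan-2-yl)silane | COc1cc(Br)cc(OC)c1O[Si](C(C)C)(C(C)C)C(C)C | intermediate
14 | {4-[(2R,3R,4S,5S)-5-(3,4-dimethoxyphenyl)-3,4-dimethyloxolan-2-yl]-2,6-dimethoxyphenoxy}tri(propan-2-yl)silane | COc1ccc([C@H]2O[C@@H](c3cc(OC)c(O[Si](C(C)C)(C(C)C)C(C)C)c(OC)c3)[C@H](C)[C@@H]2C)cc1OC | intermediate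
15 | 4-[(2R,3R,4S,5S)-5-(3,4-dimethoxyphenyl)-3,4-dimethyloxolan-2-yl]-2,6-dimethoxyphenol | COc1ccc([C@H]2O[C@@H](c3cc(OC)c(O)c(OC)c3)[C@H](C)[C@@H]2C)cc1OC | target

## Step count and least certain steps

Total: 11 steps. Longest linear sequence: 10 steps (steps 1–8, 10 and 11); step 9 is a one-step side branch.

**Step 4 (key step).** Three processes could hurt it: evaporative loss of the volatile alkene 4 before it reacts, oxidation by RuO4 at the ether α-positions once the alkene is consumed, and incomplete extraction of the water-soluble diacid from the periodate liquor. The fallback sets out from 4 and returns at 6. Alkene 4 is ozonized in CH2Cl2/MeOH at −78 °C and the crude ozonolysis mixture is reduced in the same flask with NaBH4 to the meso diol [(2R,3R,4S,5S)-3,4-dimethyloxolane-2,5-diyl]dimethanol F1, which is extractable and not volatile. F1 is then oxidized to diacid 6 with catalytic 2,2,6,6-tetramethylpiperidin-1-oxyl, catalytic NaOCl and NaClO2 in MeCN/phosphate buffer, conditions that do not epimerize α-alkoxy aldehydes.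

**Step 6.** The ring oxygen makes anhydride 7 more electrophilic than a glutaric anhydride, so uncatalysed methanolysis may compete and lower the enantiomeric purity; the bridged framework is also a new substrate for the catalyst, so discrimination of the two carbonyls may be modest. The fallback sets out from 7 and returns at 11. Anhydride 7 is opened with (S)-1-phenylethanol, Et3N and catalytic 4-(dimethylamino)pyridine to two diastereomeric hemiesters, which are separated by chromatography or crystallization. The needed one is (2S,3S,4R,5R)-3,4-dimethyl-5-{[(1S)-1-phenylethoxy]carbonyl}oxolane-2-carboxylic acid F2; the other is (2R,3R,4S,5S)-3,4-dimethyl-5-{[(1S)-1-phenylethoxy]carbonyl}oxolane-2-carboxylic acid F3. F2 is arylated with 9 under the conditions of step 7 to (1S)-1-phenylethyl (2R,3R,4S,5S)-5-(3,4-dimethoxyphenyl)-3,4-dimethyloxolane-2-carboxylate F4, and saponification with LiOH gives acid 11.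

**Step 7.** Oxidative addition of the electron-rich bromide 9 to zerovalent nickel may be slow, so the radical is lost to reduction. Facial control by the one adjacent methyl may be incomplete. Migration of the ester methyl through the bridged anhydride under carbonate would erode enantiomeric purity. The fallback sets out from 8 and returns at 10, replacing the radical by a cation. Oxidative decarboxylation of 8 with Pb(OAc)4 and pyridine in benzene gives methyl (2R,3R,4S,5RS)-5-acetoxy-3,4-dimethyloxolane-2-carboxylate F5. Ionization of F5 with BF3·OEt2 in CH2Cl2 at −78 °C in the presence of 1,2-dimethoxybenzene gives 10 by Friedel–Crafts arylation of the oxocarbenium ion para to a methoxy group and trans to the adjacent methyl.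

**Step 10.** The product and 11 carry a weak benzylic α-oxy C–H bond and an oxidizable electron-rich arene. Hydrogen-atom abstraction at C–H next to ring A, ring opening of the radical by β-scission towards a benzylic radical, or premature loss of the silyl group under carbonate (which would leave a phenolate bromide that no longer couples) could each lower the yield, and facial control is again carried by one methyl. The fallback sets out from 11 and returns at 15, making steps 9 and 11 unnecessary. Oxidative decarboxylation of 11 with Pb(OAc)4 gives (2RS,3R,4S,5S)-5-(3,4-dimethoxyphenyl)-3,4-dimethyloxolan-2-yl acetate F6. Treatment with 2,6-dimethoxyphenol and BF3·OEt2 in CH2Cl2 at −78 °C arylates the oxocarbenium ion at the position para to the hydroxyl and gives 15 directly. The low temperature is needed to keep the ring A benzylic ether from ionizing.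

## Further compounds

F1 | step 4 | meso-[(2R,3R,4S,5S)-3,4-dimethyloxolane-2,5-diyl]dimethanol | OC[C@H]1O[C@@H](CO)[C@H](C)[C@@H]1C
F2 | step 6 | (2S,3S,4R,5R)-3,4-dimethyl-5-{[(1S)-1-phenylethoxy]carbonyl}oxolane-2-carboxylic acid | OC(=O)[C@H]1O[C@@H](C(=O)O[C@@H](C)c2ccccc2)[C@H](C)[C@@H]1C
F3 | step 6 | (2R,3R,4S,5S)-3,4-dimethyl-5-{[(1S)-1-phenylethoxy]carbonyl}oxolane-2-carboxylic acid | O=C(O[C@@H](C)c1ccccc1)[C@H]1O[C@@H](C(=O)O)[C@H](C)[C@@H]1C
F4 | step 6 | (1S)-1-phenylethyl (2R,3R,4S,5S)-5-(3,4-dimethoxyphenyl)-3,4-dimethyloxolane-2-carboxylate | COc1ccc([C@H]2O[C@@H](C(=O)O[C@@H](C)c3ccccc3)[C@H](C)[C@@H]2C)cc1OC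
F5 | step 7 | methyl (2R,3R,4S,5RS)-5-acetoxy-3,4-dimethyloxolane-2-carboxylate (both anomers) | CC(=O)OC1O[C@@H](C(=O)OC)[C@H](C)[C@@H]1C
F6 | step 10 | (2RS,3R,4S,5S)-5-(3,4-dimethoxyphenyl)-3,4-dimethyloxolan-2-yl acetate (both anomers) | COc1ccc([C@H]2OC(OC(C)=O)[C@H](C)[C@@H]2C)cc1OC
A1 | alternative 1 | tert-butyl{4-[(1R)-1-{[(1S)-1-(3,4-dimethoxyphenyl)prop-2-en-1-yl]oxy}prop-2-en-1-yl]-2,6-dimethoxyphenoxy}dimethylsilane | COc1ccc([C@H](C=C)O[C@@H](c2cc(OC)c(O[Si](C)(C)C(C)(C)C)c(OC)c2)C=C)cc1OC
A2 | alternative 1 | tert-butyl{4-[(2R,3R,4S,5S)-5-(3,4-dimethoxyphenyl)-3,4-dimethyloxolan-2-yl]-2,6-dimethoxyphenoxy}dimethylsilane | COc1ccc(cc1OC)[C@H]2O[C@@H](c3cc(OC)c(O[Si](C)(C)C(C)(C)C)c(OC)c3)[C@H](C)[C@@H]2C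
A3 | alternative 2 | meso-(3R,4S)-3,4-dimethyloxolane-2,5-dione (cis-2,3-dimethylsuccinic anhydride) | O=C1OC(=O)[C@H](C)[C@@H]1C
A4 | alternative 2 | (2R,3S)-4-(3,4-dimethoxyphenyl)-2,3-dimethyl-4-oxobutanoic acid | OC(=O)[C@H](C)[C@H](C)C(=O)c1ccc(OC)c(OC)c1
A5 | alternative 3 | methyl 1-[5-(3,5-dimethoxy-4-pivaloyloxyphenyl)-3,4-dimethylfuran-2-carbonyl]pyrrolidine-2-carboxylate (auxiliary drawn without its configuration here and in A6) | COC(=O)C1CCCN1C(=O)c1oc(-c2cc(OC)c(OC(=O)C(C)(C)C)c(OC)c2)c(C)c1C
A6 | alternative 3 | methyl 1-[all-cis-5-(3,5-dimethoxy-4-pivaloyloxyphenyl)-3,4-dimethyltetrahydrofuran-2-carbonyl]pyrrolidine-2-carboxylate | COC(=O)C1CCCN1C(=O)[C@@H]2O[C@H](c3cc(OC)c(OC(=O)C(C)(C)C)c(OC)c3)[C@H](C)[C@@H]2C
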